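**Retrosynthetic overview**
- The decalin is disconnected last, by a thermal inverse-electron-demand intramolecular Diels–Alder reaction of an acyclic (2E,4E)-dienone (4π) with the proximal alkene of an (E,E)-hexadienyl terminus (2π). The substrate already carries the complete pyridine/epoxydiol half, and both carbocycles and four stereocentres form at once under control of one methyl stereocentre from (S)-citronellal.
- Enabling feature: the cyclohexene ring carries its C(CH3)=CH double bond between one ring-fusion carbon and the acyl-bearing CH, and the propenyl-bearing CH lies next to the other ring-fusion carbon. This is a Diels–Alder retron in which the aryl ketone activates the diene and the propenyl group is the unused half of a diene that served as dienophile; the four-carbon, methyl-bearing tether becomes the cyclohexane ring, and the α-keto, allylic C–H of the adduct allows correction to the all-equatorial isomer.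
- The dienone comes from C3-lithiation of the pyridine, addition to a tetraenal and oxidation; the tetraenal comes from (S)-citronellal (iodo-olefination, Suzuki coupling, allylic oxidation, Wittig).
- The pyridine/epoxydiol half comes from 5-bromo-2,4-dichloropyridine and (R)-4-silyloxycyclohexenone (aryllithium 1,2-addition, then anti epoxidation). The 2-chloride serves as a masked lactam carbonyl: it deactivates the ring nitrogen towards peracid and directs the C3-lithiation.
- Ring order: pyridine and cyclohexene are bought, then the epoxide is made, then both decalin rings form together; the pyridone is unveiled by late SNAr and global fluoride deprotection.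

Key step: step 13

Remark: 1,4-dioxaspiro[4.5]dec-6-en-8-one (7) is taken as a catalogue compound; otherwise it is one dehydrogenation step from 1,4-cyclohexanedione monoethylene acetal.

**Route**

Step 1
Reactants: 1 (S)-citronellal [(3S)-3,7-dimethyloct-6-enal]
Product: 2 (1E,4S)-1-iodo-4,8-dimethylnona-1,7-diene
Conditions: CrCl2 (6 equiv), CHI3 (2 equiv), THF/1,4-dioxane, 0 °C to rt
Reagents that add atoms: iodoform, IC(I)I
Why: Takai–Utimoto iodo-olefination, in which the gem-dichromium species from CHI3 adds to the aldehyde and eliminates anti to give the (E)-alkenyl iodide, leaves the β-methyl stereocentre and the trisubstituted alkene untouched.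

Step 2
Reactants: 2 (1E,4S)-1-iodo-4,8-dimethylnona-1,7-diene
Product: 3 (2E,4E,7S)-7,11-dimethyldodeca-2,4,10-triene
Conditions: (E)-prop-1-enylboronic acid (1.3 equiv), Pd(dppf)Cl2 (3 mol%), K3PO4, THF/H2O, 40 °C
Reagents that add atoms: (E)-prop-1-enylboronic acid, C/C=C/B(O)O
Why: Suzuki–Miyaura coupling of an alkenyl iodide with an alkenylboronic acid proceeds with retention at both partners, so the (E,E)-diene should result without disturbing the remote alkene.

Step 3
Reactants: 3 (2E,4E,7S)-7,11-dimethyldodeca-2,4,10-triene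
Product: 5 (2E,6S,8E,10E)-2,6-dimethyldodeca-2,8,10-trienal, via allylic alcohol 4 (not isolated)
Conditions: SeO2 (0.3 equiv), t-BuOOH (3 equiv), CH2Cl2, 0 °C to rt; then crude material, MnO2, CH2Cl2, rt
Reagents that add atoms: selenium dioxide, O=[Se]=O (oxygen carrier); tert-butyl hydroperoxide, CC(C)(C)OO (terminal oxygen source)
Why: SeO2/t-BuOOH allylic oxidation (ene reaction followed by [2,3]-sigmatropic shift) attacks the most electron-rich trisubstituted alkene at its (E)-methyl group, the conjugated diene being the poorer ene partner as in myrcene-type substrates, and MnO2 then oxidises only the allylic alcohol so that alcohol and aldehyde converge on the (E)-enal.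

Step 4
Reactants: 5 (2E,6S,8E,10E)-2,6-dimethyldodeca-2,8,10-trienal
Product: 6 (2E,4E,8S,10E,12E)-4,8-dimethyltetradeca-2,4,10,12-tetraenal
Conditions: Ph3P=CHCHO (1.3 equiv), toluene, 80 °C
Reagents that add atoms: (triphenylphosphoranylidene)acetaldehyde, O=CC=P(c1ccccc1)(c1ccccc1)c1ccccc1
Why: Wittig olefination with the stabilised formylmethylene ylide is (E)-selective and should stop after one homologation because the dienal formed is a poorer electrophile than the enal.

Step 5
Reactants: 7 1,4-dioxaspiro[4.5]dec-6-en-8-one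
Product: 8 (8R)-1,4-dioxaspiro[4.5]dec-6-en-8-ol
Conditions: (S)-2-methyl-CBS-oxazaborolidine (15 mol%), BH3·SMe2 (0.7 equiv), THF, −30 °C; aqueous work-up
Reagents that add atoms: none
Why: Corey–Bakshi–Shibata reduction, in which the alkenyl flank of the enone plays the large group, should deliver hydride 1,2 with the (S)-catalyst to set the (8R)-carbinol that later becomes the secondary hydroxyl of the epoxydiol.

Step 6
Reactants: 8 (8R)-1,4-dioxaspiro[4.5]dec-6-en-8-ol
Product: 9 tert-butyldimethyl{[(8R)-1,4-dioxaspiro[4.5]dec-6-en-8-yl]oxy}silane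
Conditions: TBSCl (1.2 equiv), imidazole (2 equiv), DMF, rt
Reagents that add atoms: tert-butyldimethylsilyl chloride, CC(C)(C)[Si](C)(C)Cl
Why: Standard silylation of a secondary allylic alcohol with TBSCl/imidazole; no stereocentre is affected.

Step 7
Reactants: 9 tert-butyldimethyl{[(8R)-1,4-dioxaspiro[4.5]dec-6-en-8-yl]oxy}silane
Product: 10 (4R)-4-[(tert-butyldimethylsilyl)oxy]cyclohex-2-en-1-one
Conditions: PPTS (0.2 equiv), acetone/H2O (10:1), 45 °C
Reagents that add atoms: water, O
Why: Acid-catalysed hydrolysis of the allylic dioxolane under PPTS is mild enough to keep the TBS ether and, being non-basic, does not enolise the γ-stereocentre.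

Step 8
Reactants: 11 5-bromo-2,4-dichloropyridine
Product: 12 5-bromo-2-chloro-4-[2-(trimethylsilyl)ethoxy]pyridine
Conditions: 2-(trimethylsilyl)ethanol (1.05 equiv), NaH (1.1 equiv), THF, 0 °C to rt
Reagents that add atoms: 2-(trimethylsilyl)ethanol, C[Si](C)(C)CCO
Why: Nucleophilic aromatic substitution of a 2,4-dichloropyridine by an alkoxide takes place first at C4 (para to nitrogen and here ortho to bromine), so one equivalent should give the 4-ether and leave the 2-chloride as a masked lactam carbonyl.

Step 9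
Reactants: 12 5-bromo-2-chloro-4-[2-(trimethylsilyl)ethoxy]pyridine; 10 (4R)-4-[(tert-butyldimethylsilyl)oxy]cyclohex-2-en-1-one
Product: 15 5-[(1S,4R)-4-[(tert-butyldimethylsilyl)oxy]-1-[(triethylsilyl)oxy]cyclohex-2-en-1-yl]-2-chloro-4-[2-(trimethylsilyl)ethoxy]pyridine, via aryllithium 13 (not isolated), via lithium alkoxide 14 (not isolated)
Conditions: n-BuLi (1.05 equiv), Et2O/THF, −78 °C; then 10, −78 °C; then TESOTf (1.3 equiv), −78 to 0 °C; chromatography on Et3N-deactivated silica
Reagents that add atoms: triethylsilyl trifluoromethanesulfonate, CC[Si](CC)(CC)OS(=O)(=O)C(F)(F)F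
Why: Bromine–lithium exchange followed by 1,2-addition of the aryllithium to the enone, which should occur by axial attack anti to the pseudoaxial γ-silyloxy group and so place the new tertiary oxygen cis to the OTBS oxygen, with silylation of the alkoxide in the same flask because the free tertiary allylic alcohol is acid-labile (the minor diastereomer is removed by chromatography).

Step 10
Reactants: 15 5-[(1S,4R)-4-[(tert-butyldimethylsilyl)oxy]-1-[(triethylsilyl)oxy]cyclohex-2-en-1-yl]-2-chloro-4-[2-(trimethylsilyl)ethoxy]pyridine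
Product: 16 5-[(1S,2R,5R,6R)-5-[(tert-butyldimethylsilyl)oxy]-2-[(triethylsilyl)oxy]-7-oxabicyclo[4.1.0]heptan-2-yl]-2-chloro-4-[2-(trimethylsilyl)ethoxy]pyridine
Conditions: mCPBA (2 equiv), NaHCO3, CH2Cl2, 0 °C to rt
Reagents that add atoms: 3-chloroperoxybenzoic acid, OOC(=O)c1cccc(Cl)c1
Why: Prilezhaev epoxidation, which should occur anti to the two allylic silyloxy groups that share one face (the tertiary one pseudoaxial), as with cis-3,6-bis(silyloxy)cyclohexenes, while the 2-chloro substituent makes the pyridine nitrogen too weakly nucleophilic for N-oxidation.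

Step 11
Reactants: 16 the epoxide of step 10; 6 (2E,4E,8S,10E,12E)-4,8-dimethyltetradeca-2,4,10,12-tetraenal
Product: 18 (2E,4E,8S,10E,12E)-1-{2-chloro-5-[(1S,2R,5R,6R)-5-[(tert-butyldimethylsilyl)oxy]-2-[(triethylsilyl)oxy]-7-oxabicyclo[4.1.0]heptan-2-yl]-4-[2-(trimethylsilyl)ethoxy]pyridin-3-yl}-4,8-dimethyltetradeca-2,4,10,12-tetraen-1-ol (both C1 epimers), via 3-lithiopyridine 17 (not isolated)
Conditions: LDA (1.1 equiv), THF, −78 °C; then 6 (1.2 equiv), −78 °C; aq. NH4Cl
Reagents that add atoms: none
Why: Directed ortho-lithiation at C3, the C–H flanked by chlorine and the alkoxy group, is fast with LDA at −78 °C, a temperature at which the 3-lithio-2-chloropyridine neither loses LiCl nor attacks the epoxide, and the aryllithium then adds 1,2 to the dienal (the new carbinol centre is removed in step 12).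

Step 12
Reactants: 18 the tetraenyl carbinol of step 11
Product: 19 (2E,4E,8S,10E,12E)-1-{2-chloro-5-[(1S,2R,5R,6R)-5-[(tert-butyldimethylsilyl)oxy]-2-[(triethylsilyl)oxy]-7-oxabicyclo[4.1.0]heptan-2-yl]-4-[2-(trimethylsilyl)ethoxy]pyridin-3-yl}-4,8-dimethyltetradeca-2,4,10,12-tetraen-1-one
Conditions: Dess–Martin periodinane (1.3 equiv), NaHCO3, CH2Cl2, 0 °C; product kept cold and used directly
Reagents that add atoms: none
Why: Dess–Martin oxidation of a doubly allylic secondary alcohol under buffered conditions gives the aryl dienyl ketone without touching alkene geometry, epoxide or silyl ethers.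

Step 13
Reactants: 19 the tetraenone of step 12
Product: 20 {2-chloro-5-[(1S,2R,5R,6R)-5-[(tert-butyldimethylsilyl)oxy]-2-[(triethylsilyl)oxy]-7-oxabicyclo[4.1.0]heptan-2-yl]-4-[2-(trimethylsilyl)ethoxy]pyridin-3-yl}[(1R,2R,4aS,7S,8aR)-4,7-dimethyl-1-[(E)-prop-1-enyl]-1,2,4a,5,6,7,8,8a-octahydronaphthalen-2-yl]methanone (trans-fused; acyl cis to propenyl)
Conditions: toluene (0.005 M), BHT (10 mol%), 120 °C, sealed tube, argon
Reagents that add atoms: none
Why: Thermal intramolecular Diels–Alder reaction with inverse electron demand: the s-cis (2E,4E)-dienone, its LUMO lowered by the 2-chloropyridyl ketone, is the 4π component and the proximal C10=C11 bond of the (E,E)-hexadienyl terminus is the 2π component, so the C5–C10 and C2–C11 bonds (chain numbering) form suprafacially in one concerted, asynchronous event; the closest known reaction type is the thermal type 1 IMDA of 1,7,9-decatrienes that carry the activating carbonyl on the diene. The cyclohexene ring closes as the [4+2] ring itself, and the cyclohexane ring closes at the same moment through the four-carbon tether attached to the diene terminus, which adopts a chair-like arrangement. The E geometries of diene and dienophile fix the relative configuration of the four new centres; the propenyl group lies endo and the tether exo, which gives the trans ring fusion (the C4 methyl group also clashes with the tether in the cis-fused alternative), and the C8 methyl group, equatorial in the chair-like tether, selects the π-face and hence the absolute configuration. The selectivity needed is the pairing of the π systems: the opposite pairing (hexadienyl as 4π, γ,δ-bond of the dienone as 2π) would have to create a quaternary carbon at the methyl-bearing C4, bond at the methyl-capped diene terminus and use the disfavoured s-cis hexadiene, whereas the wanted mode joins two CH termini and uses a dienone whose C4 methyl group favours the s-cis form. The acyl-bearing centre emerges pseudoaxial, cis to the propenyl group, and is corrected in step 14.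

Step 14
Reactants: 20 the cycloadduct of step 13
Product: 22 {5-[(1S,2R,5R,6R)-5-[(tert-butyldimethylsilyl)oxy]-2-[(triethylsilyl)oxy]-7-oxabicyclo[4.1.0]heptan-2-yl]-2,4-bis[2-(trimethylsilyl)ethoxy]pyridin-3-yl}[(1R,2S,4aS,7S,8aR)-4,7-dimethyl-1-[(E)-prop-1-enyl]-1,2,4a,5,6,7,8,8a-octahydronaphthalen-2-yl]methanone, via epimerised chloro ketone 21 (not isolated)
Conditions: 2-(trimethylsilyl)ethanol (3 equiv), NaH (2 equiv), THF, 0 °C, then 45 °C
Reagents that add atoms: 2-(trimethylsilyl)ethanol, C[Si](C)(C)CCO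
Why: Alkoxide-mediated epimerisation and nucleophilic aromatic substitution: the α-keto, allylic centre equilibrates through the enolate (kinetic α-protonation keeps the β,γ-alkene) to the all-equatorial isomer with acyl trans to propenyl, and the same alkoxide displaces the chloride ortho to the ketone, any exchange at C4 being degenerate.

Step 15
Reactants: 22 the bis[2-(trimethylsilyl)ethyl] ether of step 14
Product: 23 3-{[(1R,2S,4aS,7S,8aR)-4,7-dimethyl-1-[(E)-prop-1-enyl]-1,2,4a,5,6,7,8,8a-octahydronaphthalen-2-yl]carbonyl}-5-[(1S,2R,5R,6S)-2,5-dihydroxy-7-oxabicyclo[4.1.0]heptan-2-yl]-4-hydroxypyridin-2(1H)-one (target)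
Conditions: TBAF (8 equiv), THF, 0 °C to rt; AcOH quench
Reagents that add atoms: none
Why: Fluoride-induced global deprotection, which cleaves both silyl ethers and fragments both 2-(trimethylsilyl)ethyl hetaryl ethers (ethene and Me3SiF) to release the 4-hydroxy-2-pyridone, while the epoxide is safe from the pyridone oxygen because the ring is attached cis to the epoxide oxygen and has no backside access.

**Compound list**

1 | (S)-citronellal, (3S)-3,7-dimethyloct-6-enal | O=CC[C@@H](C)CCC=C(C)C | starting material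
2 | (1E,4S)-1-iodo-4,8-dimethylnona-1,7-diene | I/C=C/C[C@@H](C)CCC=C(C)C | intermediate
3 | (2E,4E,7S)-7,11-dimethyldodeca-2,4,10-triene | C/C=C/C=C/C[C@@H](C)CCC=C(C)C | intermediate
4 | (2E,6S,8E,10E)-2,6-dimethyldodeca-2,8,10-trien-1-ol | C/C=C/C=C/C[C@@H](C)CC/C=C(\C)CO | intermediate (not isolated)
5 | (2E,6S,8E,10E)-2,6-dimethyldodeca-2,8,10-trienal | C/C=C/C=C/C[C@@H](C)CC/C=C(\C)C=O | intermediate
6 | (2E,4E,8S,10E,12E)-4,8-dimethyltetradeca-2,4,10,12-tetraenal | C/C=C/C=C/C[C@@H](C)CC/C=C(C)/C=C/C=O | intermediate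
7 | 1,4-dioxaspiro[4.5]dec-6-en-8-one | O=C1C=CC2(CC1)OCCO2 | starting material
8 | (8R)-1,4-dioxaspiro[4.5]dec-6-en-8-ol | O[C@H]1C=CC2(CC1)OCCO2 | intermediate
9 | tert-butyldimethyl{[(8R)-1,4-dioxaspiro[4.5]dec-6-en-8-yl]oxy}silane | CC(C)(C)[Si](C)(C)O[C@H]1C=CC2(CC1)OCCO2 | intermediate
10 | (4R)-4-[(tert-butyldimethylsilyl)oxy]cyclohex-2-en-1-one | CC(C)(C)[Si](C)(C)O[C@H]1C=CC(=O)CC1 | intermediate
11 | 5-bromo-2,4-dichloropyridine | Clc1cc(Cl)c(Br)cn1 | starting material
12 | 5-bromo-2-chloro-4-[2-(trimethylsilyl)ethoxy]pyridine | C[Si](C)(C)CCOc1cc(Cl)ncc1Br | intermediate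
13 | {6-chloro-4-[2-(trimethylsilyl)ethoxy]pyridin-3-yl}lithium | [Li]c1cnc(Cl)cc1OCC[Si](C)(C)C | intermediate (not isolated)
14 | lithium (1S,4R)-4-[(tert-butyldimethylsilyl)oxy]-1-{6-chloro-4-[2-(trimethylsilyl)ethoxy]pyridin-3-yl}cyclohex-2-en-1-olate | C[Si](C)(C)CCOc1cc(Cl)ncc1[C@]2(O[Li])CC[C@@H](O[Si](C)(C)C(C)(C)C)C=C2 | intermediate (not isolated)
15 | 5-[(1S,4R)-4-[(tert-butyldimethylsilyl)oxy]-1-[(triethylsilyl)oxy]cyclohex-2-en-1-yl]-2-chloro-4-[2-(trimethylsilyl)ethoxy]pyridine | C[Si](C)(C)CCOc1cc(Cl)ncc1[C@]2(O[Si](CC)(CC)CC)CC[C@@H](O[Si](C)(C)C(C)(C)C)C=C2 | intermediate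
16 | 5-[(1S,2R,5R,6R)-5-[(tert-butyldimethylsilyl)oxy]-2-[(triethylsilyl)oxy]-7-oxabicyclo[4.1.0]heptan-2-yl]-2-chloro-4-[2-(trimethylsilyl)ethoxy]pyridine | C[Si](C)(C)CCOc1cc(Cl)ncc1[C@]2(O[Si](CC)(CC)CC)CC[C@@H](O[Si](C)(C)C(C)(C)C)[C@@H]3O[C@@H]32 | intermediate
17 | 3-lithio derivative of 16 | C[Si](C)(C)CCOc1c([Li])c(Cl)ncc1[C@]2(O[Si](CC)(CC)CC)CC[C@@H](O[Si](C)(C)C(C)(C)C)[C@@H]3O[C@@H]32 | intermediate (not isolated)
18 | pyridin-3-yl tetraenyl carbinol (C1 epimers), (2E,4E,8S,10E,12E)-chain | C[Si](C)(C)CCOc1c(C(O)/C=C/C(C)=C/CC[C@H](C)C/C=C/C=C/C)c(Cl)ncc1[C@]2(O[Si](CC)(CC)CC)CC[C@@H](O[Si](C)(C)C(C)(C)C)[C@@H]3O[C@@H]32 | intermediate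
19 | pyridin-3-yl (2E,4E,8S,10E,12E)-4,8-dimethyltetradeca-2,4,10,12-tetraenyl ketone | C[Si](C)(C)CCOc1c(C(=O)/C=C/C(C)=C/CC[C@H](C)C/C=C/C=C/C)c(Cl)ncc1[C@]2(O[Si](CC)(CC)CC)CC[C@@H](O[Si](C)(C)C(C)(C)C)[C@@H]3O[C@@H]32 | intermediate
20 | cycloadduct, (1R,2R,4aS,7S,8aR)-decalin, 2-chloropyridine | C/C=C/[C@@H]1[C@H]2C[C@@H](C)CC[C@@H]2C(C)=C[C@@H]1C(=O)c1c(OCC[Si](C)(C)C)c([C@]2(O[Si](CC)(CC)CC)CC[C@@H](O[Si](C)(C)C(C)(C)C)[C@@H]3O[C@@H]32)cnc1Cl | intermediate
21 | epimerised chloro ketone, (1R,2S,4aS,7S,8aR)-decalin | C/C=C/[C@@H]1[C@H]2C[C@@H](C)CC[C@@H]2C(C)=C[C@H]1C(=O)c1c(OCC[Si](C)(C)C)c([C@]2(O[Si](CC)(CC)CC)CC[C@@H](O[Si](C)(C)C(C)(C)C)[C@@H]3O[C@@H]32)cnc1Cl | intermediate (not isolated)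
22 | 2,4-bis[2-(trimethylsilyl)ethoxy]pyridine ketone, (1R,2S,4aS,7S,8aR)-decalin | C/C=C/[C@@H]1[C@H]2C[C@@H](C)CC[C@@H]2C(C)=C[C@H]1C(=O)c1c(OCC[Si](C)(C)C)c([C@]2(O[Si](CC)(CC)CC)CC[C@@H](O[Si](C)(C)C(C)(C)C)[C@@H]3O[C@@H]32)cnc1OCC[Si](C)(C)C | intermediate
23 | CNP0494338.1, 3-acyl-5-(epoxydihydroxycyclohexyl)-4-hydroxypyridin-2(1H)-one | C/C=C/[C@@H]1[C@H]2C[C@@H](C)CC[C@@H]2C(C)=C[C@H]1C(=O)c1c(O)c([C@]2(O)CC[C@@H](O)[C@@H]3O[C@@H]32)c[nH]c1=O | target

**Step count**
Total: 15 steps. Longest linear sequence: 10 steps (5, 6, 7, 9, 10, 11, 12, 13, 14, 15).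

**Three steps most likely to fail**

1. Step 13 (key step). The cycloaddition may pair the π systems the other way round (hexadienyl terminus as 4π partner, γ,δ-bond of the dienone as 2π partner), or endo and π-facial control may erode at the temperature required. The fallback replaces the 2π partner by an enyne, which cannot serve as a diene. It sets out from 2: Sonogashira coupling with propyne (Pd(PPh3)2Cl2, CuI, Et3N) should give the enyne (4E,7S)-7,11-dimethyldodeca-4,10-dien-2-yne F1. The SeO2/t-BuOOH–MnO2 sequence of step 3 should give (2E,6S,8E)-2,6-dimethyldodeca-2,8-dien-10-ynal F2, and the Wittig reaction of step 4 should give (2E,4E,8S,10E)-4,8-dimethyltetradeca-2,4,10-trien-12-ynal F3. Lithiation of 16 as in step 11 and addition to F3 should give the trienynyl carbinol F4, and Dess–Martin oxidation the trienynyl ketone F5. Heating as in step 13 should give the propynyl cycloadduct F6. Ruthenium-catalysed trans-hydrosilylation ([Cp*Ru(MeCN)3]PF6, (EtO)3SiH) should give the alkenyl triethoxysilane F7, and protodesilylation with AgF in aqueous THF/MeOH should deliver the (E)-propenyl group, returning to the route at 20.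

2. Step 10. The peracid may be delivered to the face syn to the silyloxy groups, or the electron-poor alkene may react so slowly that oxidation at nitrogen competes. The fallback separates face selection from oxygen-atom transfer. It sets out from 15: OsO4 (cat.)/NMO dihydroxylation, which follows the empirical rule of attack anti to allylic oxygen substituents and does not oxidise pyridine nitrogen, should give the cis-diol F8. Trimethyl orthoacetate/PPTS should give the cyclic orthoacetate F9. Acetyl bromide should open it with inversion at the less hindered carbon to the bromo acetate F10. K2CO3/MeOH should then close the epoxide with a second inversion (overall retention at both carbons), returning to the route at 16.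

3. Step 14. Chloride displacement at the hindered C2 may be incomplete, the ring double bond may migrate into conjugation with the ketone under alkoxide, or the alkoxide may attack the carbonyl group. The fallback separates the two events and makes the C–O bond by catalysis. It sets out from 20: DBU in toluene at 60 °C should equilibrate the α-centre to give the chloro ketone 21, which is isolated. Palladium-catalysed C–O coupling of the 2-chloropyridine with 2-(trimethylsilyl)ethanol (Pd precatalyst with a bulky biarylphosphine, Cs2CO3, toluene, 80 °C) should then give 22, where the route is rejoined. This fallback makes no compound outside the list (F0).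

**Further compounds**

F1 | step 13 | (4E,7S)-7,11-dimethyldodeca-4,10-dien-2-yne | CC#C/C=C/C[C@@H](C)CCC=C(C)C
F2 | step 13 | (2E,6S,8E)-2,6-dimethyldodeca-2,8-dien-10-ynal | CC#C/C=C/C[C@@H](C)CC/C=C(\C)C=O
F3 | step 13 | (2E,4E,8S,10E)-4,8-dimethyltetradeca-2,4,10-trien-12-ynal | CC#C/C=C/C[C@@H](C)CC/C=C(C)/C=C/C=O
F4 | step 13 | pyridin-3-yl trienynyl carbinol (C1 epimers) | C[Si](C)(C)CCOc1c(C(O)/C=C/C(C)=C/CC[C@H](C)C/C=C/C#CC)c(Cl)ncc1[C@]2(O[Si](CC)(CC)CC)CC[C@@H](O[Si](C)(C)C(C)(C)C)[C@@H]3O[C@@H]32
F5 | step 13 | pyridin-3-yl (2E,4E,8S,10E)-4,8-dimethyltetradeca-2,4,10-trien-12-ynyl ketone | C[Si](C)(C)CCOc1c(C(=O)/C=C/C(C)=C/CC[C@H](C)C/C=C/C#CC)c(Cl)ncc1[C@]2(O[Si](CC)(CC)CC)CC[C@@H](O[Si](C)(C)C(C)(C)C)[C@@H]3O[C@@H]32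
F6 | step 13 | propynyl cycloadduct, trans-fused decalin with acyl cis to propynyl | CC#C[C@@H]1[C@H]2C[C@@H](C)CC[C@@H]2C(C)=C[C@@H]1C(=O)c1c(OCC[Si](C)(C)C)c([C@]2(O[Si](CC)(CC)CC)CC[C@@H](O[Si](C)(C)C(C)(C)C)[C@@H]3O[C@@H]32)cnc1Cl
F7 | step 13 | alkenyl triethoxysilane from trans-hydrosilylation of F6 | C/C(=C/[C@@H]1[C@H]2C[C@@H](C)CC[C@@H]2C(C)=C[C@@H]1C(=O)c1c(OCC[Si](C)(C)C)c([C@]2(O[Si](CC)(CC)CC)CC[C@@H](O[Si](C)(C)C(C)(C)C)[C@@H]3O[C@@H]32)cnc1Cl)[Si](OCC)(OCC)OCC
F8 | step 10 | cis-2,3-diol anti to both silyloxy groups | C[Si](C)(C)CCOc1cc(Cl)ncc1[C@]2(O[Si](CC)(CC)CC)CC[C@@H](O[Si](C)(C)C(C)(C)C)[C@H](O)[C@@H]2O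
F9 | step 10 | cyclic orthoacetate of F8 | C[Si](C)(C)CCOc1cc(Cl)ncc1[C@]2(O[Si](CC)(CC)CC)CC[C@@H](O[Si](C)(C)C(C)(C)C)[C@@H]3OC(C)(OC)O[C@H]23
F10 | step 10 | trans-bromo acetate | C[Si](C)(C)CCOc1cc(Cl)ncc1[C@]2(O[Si](CC)(CC)CC)CC[C@@H](O[Si](C)(C)C(C)(C)C)[C@@H](Br)[C@@H]2OC(C)=O
F0 | step 14 | none | none
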